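## Retrosynthetic overview

1. Target 18 ⇒ allyl ester 17 ⇒ (C8'–O acyl bond) diol 14 + (S)-half ester 16, the latter from the prochiral diester 15 by enzymatic desymmetrisation.
2. 14 ⇒ aldehyde 13 (C8' one oxidation level up) ⇒ C1'–C6' bond: enantioselective intramolecular Mukaiyama aldol of the acyclic cis-enedione silyl enol ether 11. This closes the cyclohexenone C1'–C6', the only carbocycle and so the last ring formed, and sets both ring stereocentres.
3. Enabling feature: C6' is α to C8' and β to the C1' carbinol (aldol triad C8'–C6'–C1'–O), and C1'(O)–C2'=C3'–C4'(=O) is a cis-ene-1,4-dione, i.e. the four carbons of a furan. So 11 ⇒ 2,3,5-trisubstituted furan 9 by photooxygenation (the furan is a temporary ring, opened before the carbocycle closes).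
4. 9 ⇒ 3-methylfuran-2-carbaldehyde 1 + methyl 3-methylbut-2-enoate 3 (2Z,4E chain by lactone opening) + 2-methylprop-2-en-1-ol 6 (Heck reaction, supplies C5', C6', C8' and the C6' methyl).

Key step: step 7

Locants: ring carbons C1' (carbinol), C2'(Me)=C3', C4' (ketone), C5'H2, C6' (quaternary); C8' is the oxygenated carbon on C6'; C1–C5 is the dienoic acid chain.

Assumption: the catalyst antipode that gives (1R,6R)-13 is taken to be found by testing both enantiomers of the IDPi acid, and pig liver esterase is taken to give the (S)-half ester 16.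

## Route

Step 1
Reactants: 1 3-methylfuran-2-carbaldehyde
Product: 2 5-bromo-3-methylfuran-2-carbaldehyde
Conditions: Br2 (1.05 equiv), ClCH2CH2Cl, 60 °C, dark
Reagents that add atoms: bromine, BrBr
Why: electrophilic aromatic bromination should go to C5, the only free α-position of the furan, while the formyl group tempers the ring against over-bromination.

Step 2
Reactants: 2 5-bromo-3-methylfuran-2-carbaldehyde; 3 methyl 3-methylbut-2-enoate
Product: 5 (2Z,4E)-5-(5-bromo-3-methylfuran-2-yl)-3-methylpenta-2,4-dienoic acid, via dihydropyranone 4 (not isolated)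
Conditions: 3, LiN(i-Pr)2, THF, −78 °C; 2, −78 → 25 °C; KOt-Bu, 0 → 25 °C; aq. HCl
Reagents that add atoms: none
Why: vinylogous aldol addition of the ester dienolate (the α-adduct equilibrates to the γ-adduct on warming) and lactonisation give 4, whose ring locks the C2=C3 bond cis, so that E1cB ring opening with alkoxide should deliver the 2Z acid with a new 4E alkene.

Step 3
Reactants: 5 (2Z,4E)-5-(5-bromo-3-methylfuran-2-yl)-3-methylpenta-2,4-dienoic acid; 6 2-methylprop-2-en-1-ol
Product: 7 (2Z,4E)-3-methyl-5-[3-methyl-5-(2-methyl-3-oxopropyl)furan-2-yl]penta-2,4-dienoic acid (racemic)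
Conditions: Pd(OAc)2 (5 mol%), Bu4NCl, NaHCO3, 6 (3 equiv), DMF, 50 °C; aq. HCl
Reagents that add atoms: none
Why: Heck reaction of the furyl bromide at the CH2 terminus of the 1,1-disubstituted alkene, with β-hydride elimination toward the carbinol and enol-to-aldehyde tautomerisation, should give the α-methyl aldehyde; its stereocentre is racemic and is erased in step 5.

Step 4
Reactants: 7 (2Z,4E)-3-methyl-5-[3-methyl-5-(2-methyl-3-oxopropyl)furan-2-yl]penta-2,4-dienoic acid
Product: 8 allyl (2Z,4E)-3-methyl-5-[3-methyl-5-(2-methyl-3-oxopropyl)furan-2-yl]penta-2,4-dienoate (racemic)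
Conditions: allyl bromide, KHCO3, DMF, 25 °C
Reagents that add atoms: allyl bromide, C=CCBr
Why: SN2 O-alkylation of the carboxylate under bicarbonate should leave the enolisable aldehyde and the 2Z alkene untouched and installs an ester that is removed at the end without base or acid.

Step 5
Reactants: 8 allyl (2Z,4E)-3-methyl-5-[3-methyl-5-(2-methyl-3-oxopropyl)furan-2-yl]penta-2,4-dienoate
Product: 9 allyl (2Z,4E)-3-methyl-5-{3-methyl-5-[(E)-2-methyl-3-(triethylsilyloxy)prop-2-en-1-yl]furan-2-yl}penta-2,4-dienoate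
Conditions: Et3SiOTf, Et3N, CH2Cl2, −78 → 0 °C
Reagents that add atoms: triethylsilyl trifluoromethanesulfonate, CC[Si](CC)(CC)OS(=O)(=O)C(F)(F)F
Why: soft enolisation and O-silylation of the only enolisable carbonyl fixes the future C6' nucleophile regiospecifically as a trisubstituted silyl enol ether (mainly E expected; either isomer serves).

Step 6
Reactants: 9 allyl (2Z,4E)-3-methyl-5-{3-methyl-5-[(E)-2-methyl-3-(triethylsilyloxy)prop-2-en-1-yl]furan-2-yl}penta-2,4-dienoate
Product: 11 allyl (2Z,4E,7Z,11E)-3,7,11-trimethyl-6,9-dioxo-12-(triethylsilyloxy)dodeca-2,4,7,11-tetraenoate, via furan endoperoxide 10 (not isolated)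
Conditions: O2, tetraphenylporphyrin (0.5 mol%), visible light, CH2Cl2, −78 °C; Me2S, −78 → −20 °C; cold water wash, used crude
Reagents that add atoms: dioxygen, O=O
Why: furan photooxygenation ([4+2] addition of singlet oxygen across C1'/C4') and sulfide reduction of the ozonide-like endoperoxide should unmask the ene-1,4-dione with the Z geometry dictated by the former ring; the trisubstituted furan is expected to react far faster with singlet oxygen than the silyl enol ether or the electron-poor dienoate.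

Step 7
Reactants: 11 allyl (2Z,4E,7Z,11E)-3,7,11-trimethyl-6,9-dioxo-12-(triethylsilyloxy)dodeca-2,4,7,11-tetraenoate
Product: 13 allyl (2Z,4E)-5-[(1R,6R)-6-formyl-1-hydroxy-2,6-dimethyl-4-oxocyclohex-2-en-1-yl]-3-methylpenta-2,4-dienoate, via silyl ether 12 (not isolated)
Conditions: chiral BINOL-derived imidodiphosphorimidate (IDPi) acid (2 mol%, silylated in situ by 11), toluene/CH2Cl2, 0.02 M, −78 °C; then HF·pyridine, THF, 0 °C
Reagents that add atoms: none
Why: Proposed new method: the silylated IDPi ion pair transfers its silyl group to the C1' ketone oxygen of 11, the tethered silyl enol ether adds through C6' to C1', and the C8' silyloxocarbenium ion hands its silyl group back to the chiral anion, so the aldehyde is released and the catalyst turns over, after which HF·pyridine cleaves the tertiary silyl ether. The closest known reaction type is the silylium-ion-pair (IDPi) catalysed enantioselective Mukaiyama aldol addition of silyl enolates to ketones, together with Lewis-acid intramolecular Mukaiyama aldol cyclisations; the use on a furan-derived cis-enedione with an aldehyde enol silane is the new element. The cyclohexenone ring closes through the C1'–C6' bond in a 6-exo-trig (6-enolexo) mode. C1' and C6' are formed together: an open, antiperiplanar half-chair transition state with the dienyl chain on C1' and the methyl on C6' pseudo-equatorial should place O1' trans to C8', and the chiral anion paired with the silyloxocarbenium ion selects the ketone face and with it the absolute configuration. The step needs site selectivity for C1', which ring size secures (addition to C4' or C3' would give a three- or four-membered ring, addition to C2' is a 5-endo closure), and it needs the Z geometry of the enedione, which the furan ring hands on.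

Step 8
Reactants: 13 allyl (2Z,4E)-5-[(1R,6R)-6-formyl-1-hydroxy-2,6-dimethyl-4-oxocyclohex-2-en-1-yl]-3-methylpenta-2,4-dienoate
Product: 14 allyl (2Z,4E)-5-[(1R,6S)-1-hydroxy-6-(hydroxymethyl)-2,6-dimethyl-4-oxocyclohex-2-en-1-yl]-3-methylpenta-2,4-dienoate
Conditions: NaBH(OAc)3, AcOH, MeCN, 0 °C; pH 5 aqueous work-up; used at once
Reagents that add atoms: none
Why: hydroxyl-directed triacetoxyborohydride reduction (the C1' hydroxyl binds boron and delivers hydride to the neighbouring aldehyde) should spare the enone and the esters, and the acidic medium should keep the new 8'-hydroxyl from adding to C2' of the enone.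

Step 9
Reactants: 15 dimethyl 3-hydroxy-3-methylpentanedioate
Product: 16 (3S)-3-hydroxy-5-methoxy-3-methyl-5-oxopentanoic acid
Conditions: pig liver esterase, aqueous phosphate buffer pH 8, 25 °C; acidification to pH 2, extraction
Reagents that add atoms: water, O
Why: enzymatic desymmetrisation (hydrolysis of one of the two enantiotopic ester groups of the prochiral diester) sets the glutarate stereocentre; the (S)-half ester is expected.

Step 10
Reactants: 14 allyl (2Z,4E)-5-[(1R,6S)-1-hydroxy-6-(hydroxymethyl)-2,6-dimethyl-4-oxocyclohex-2-en-1-yl]-3-methylpenta-2,4-dienoate; 16 (3S)-3-hydroxy-5-methoxy-3-methyl-5-oxopentanoic acid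
Product: 17 allyl (2Z,4E)-5-[(1R,6S)-1-hydroxy-6-({[(3R)-3-hydroxy-5-methoxy-3-methyl-5-oxopentanoyl]oxy}methyl)-2,6-dimethyl-4-oxocyclohex-2-en-1-yl]-3-methylpenta-2,4-dienoate
Conditions: dicyclohexylcarbodiimide, 4-(dimethylamino)pyridinium p-toluenesulfonate (0.3 equiv), CH2Cl2, 0 °C
Reagents that add atoms: none
Why: Steglich-type carbodiimide esterification should acylate only the primary C8' hydroxyl (the C1' and glutarate tertiary alcohols are inert), the buffered pyridinium salt keeps the medium non-basic, and the glutarate centre is not touched (its descriptor changes from S to R only through priority).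

Step 11
Reactants: 17 allyl (2Z,4E)-5-[(1R,6S)-1-hydroxy-6-({[(3R)-3-hydroxy-5-methoxy-3-methyl-5-oxopentanoyl]oxy}methyl)-2,6-dimethyl-4-oxocyclohex-2-en-1-yl]-3-methylpenta-2,4-dienoate
Product: 18 (2Z,4E)-5-[(1R,6S)-1-hydroxy-6-({[(3R)-3-hydroxy-5-methoxy-3-methyl-5-oxopentanoyl]oxy}methyl)-2,6-dimethyl-4-oxocyclohex-2-en-1-yl]-3-methylpenta-2,4-dienoic acid (CNP0274837.1)
Conditions: Pd(PPh3)4 (5 mol%), morpholine (3 equiv), THF, 25 °C; citric acid work-up
Reagents that add atoms: none
Why: Tsuji–Trost deallylation (zerovalent palladium ionises the allyl ester and morpholine captures the π-allyl unit) should free the acid under neutral conditions that spare the methyl ester, the C8' ester, the enone and both tertiary alcohols.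

## Compound list

1 | 3-methylfuran-2-carbaldehyde | Cc1ccoc1C=O | starting material
2 | 5-bromo-3-methylfuran-2-carbaldehyde | Cc1cc(Br)oc1C=O | intermediate
3 | methyl 3-methylbut-2-enoate | COC(=O)C=C(C)C | starting material
4 | 6-(5-bromo-3-methylfuran-2-yl)-4-methyl-5,6-dihydro-2H-pyran-2-one (racemic, not isolated) | CC1=CC(=O)OC(C1)c1oc(Br)cc1C | intermediate
5 | (2Z,4E)-5-(5-bromo-3-methylfuran-2-yl)-3-methylpenta-2,4-dienoic acid | Cc1cc(Br)oc1/C=C/C(C)=C\C(=O)O | intermediate
6 | 2-methylprop-2-en-1-ol | C=C(C)CO | starting material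
7 | (2Z,4E)-3-methyl-5-[3-methyl-5-(2-methyl-3-oxopropyl)furan-2-yl]penta-2,4-dienoic acid (racemic) | CC(C=O)Cc1cc(C)c(/C=C/C(C)=C\C(=O)O)o1 | intermediate
8 | allyl (2Z,4E)-3-methyl-5-[3-methyl-5-(2-methyl-3-oxopropyl)furan-2-yl]penta-2,4-dienoate (racemic) | CC(C=O)Cc1cc(C)c(/C=C/C(C)=C\C(=O)OCC=C)o1 | intermediate
9 | allyl (2Z,4E)-3-methyl-5-{3-methyl-5-[(E)-2-methyl-3-(triethylsilyloxy)prop-2-en-1-yl]furan-2-yl}penta-2,4-dienoate | CC[Si](CC)(CC)O/C=C(\C)Cc1cc(C)c(/C=C/C(C)=C\C(=O)OCC=C)o1 | intermediate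
10 | allyl (2Z,4E)-3-methyl-5-{6-methyl-4-[(E)-2-methyl-3-(triethylsilyloxy)prop-2-en-1-yl]-2,3,7-trioxabicyclo[2.2.1]hept-5-en-1-yl}penta-2,4-dienoate (racemic, not isolated) | C=CCOC(=O)/C=C(C)\C=C\C12OOC(C/C(C)=C/O[Si](CC)(CC)CC)(O1)C=C2C | intermediate
11 | allyl (2Z,4E,7Z,11E)-3,7,11-trimethyl-6,9-dioxo-12-(triethylsilyloxy)dodeca-2,4,7,11-tetraenoate | CC[Si](CC)(CC)O/C=C(\C)CC(=O)/C=C(C)\C(=O)/C=C/C(C)=C\C(=O)OCC=C | intermediate
12 | allyl (2Z,4E)-5-[(1R,6R)-6-formyl-2,6-dimethyl-4-oxo-1-(triethylsilyloxy)cyclohex-2-en-1-yl]-3-methylpenta-2,4-dienoate (not isolated) | O=C[C@]1(C)CC(=O)C=C(C)[C@]1(O[Si](CC)(CC)CC)/C=C/C(C)=C\C(=O)OCC=C | intermediate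
13 | allyl (2Z,4E)-5-[(1R,6R)-6-formyl-1-hydroxy-2,6-dimethyl-4-oxocyclohex-2-en-1-yl]-3-methylpenta-2,4-dienoate | O=C[C@]1(C)CC(=O)C=C(C)[C@]1(O)/C=C/C(C)=C\C(=O)OCC=C | intermediate
14 | allyl (2Z,4E)-5-[(1R,6S)-1-hydroxy-6-(hydroxymethyl)-2,6-dimethyl-4-oxocyclohex-2-en-1-yl]-3-methylpenta-2,4-dienoate | OC[C@]1(C)CC(=O)C=C(C)[C@]1(O)/C=C/C(C)=C\C(=O)OCC=C | intermediate
15 | dimethyl 3-hydroxy-3-methylpentanedioate | COC(=O)CC(C)(O)CC(=O)OC | starting material
16 | (3S)-3-hydroxy-5-methoxy-3-methyl-5-oxopentanoic acid | COC(=O)C[C@@](C)(O)CC(=O)O | intermediate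
17 | allyl (2Z,4E)-5-[(1R,6S)-1-hydroxy-6-({[(3R)-3-hydroxy-5-methoxy-3-methyl-5-oxopentanoyl]oxy}methyl)-2,6-dimethyl-4-oxocyclohex-2-en-1-yl]-3-methylpenta-2,4-dienoate | COC(=O)C[C@@](C)(O)CC(=O)OC[C@]1(C)CC(=O)C=C(C)[C@]1(O)/C=C/C(C)=C\C(=O)OCC=C | intermediate
18 | (2Z,4E)-5-[(1R,6S)-1-hydroxy-6-({[(3R)-3-hydroxy-5-methoxy-3-methyl-5-oxopentanoyl]oxy}methyl)-2,6-dimethyl-4-oxocyclohex-2-en-1-yl]-3-methylpenta-2,4-dienoic acid | COC(=O)C[C@@](C)(O)CC(=O)OC[C@]1(C)CC(=O)C=C(C)[C@]1(O)/C=C/C(C)=C\C(=O)O | target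

## Step count and risks

Total steps: 11. Longest linear sequence: 10 (steps 1–8, 10 and 11); step 9 is the side branch.

Steps most likely to fail:

**Step 7 (proposed new method).** The risk is poor facial control (low enantio- or diastereoselectivity in a ring closure that joins two fully substituted carbons). Lewis-acid-induced Z-to-E isomerisation of the enedione or Nazarov-type closure of the cross-conjugated C1' dienone could also outrun the aldol. The fallback uses known chemistry and takes the absolute configuration from the enantiopure acid 16 by diastereomer separation instead of from a catalyst. It sets out from 11. Cyclisation with BF3·OEt2 (1.1 equiv, CH2Cl2, −78 °C), an ordinary Lewis-acid intramolecular Mukaiyama aldol, should give the racemic aldol, i.e. 13 together with its enantiomer allyl (2Z,4E)-5-[(1S,6S)-6-formyl-1-hydroxy-2,6-dimethyl-4-oxocyclohex-2-en-1-yl]-3-methylpenta-2,4-dienoate F1. Reduction as in step 8 gives 14 together with allyl (2Z,4E)-5-[(1S,6R)-1-hydroxy-6-(hydroxymethyl)-2,6-dimethyl-4-oxocyclohex-2-en-1-yl]-3-methylpenta-2,4-dienoate F2. Esterification with 16 as in step 10 gives 17 together with the diastereomer allyl (2Z,4E)-5-[(1S,6R)-1-hydroxy-6-({[(3R)-3-hydroxy-5-methoxy-3-methyl-5-oxopentanoyl]oxy}methyl)-2,6-dimethyl-4-oxocyclohex-2-en-1-yl]-3-methylpenta-2,4-dienoate F3, which is removed by chromatography. The route is rejoined at 17.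

**Step 8.** Once the 8'-hydroxyl is free beside the enone, intramolecular oxa-Michael addition to C2' can form a bridged ether (the known fate of 8'-hydroxylated abscisic acids). This can happen during reduction, work-up or the acylation of step 10. The fallback removes the Michael acceptor before the hydroxyl appears and sets out from 13. NaBH4 (excess) with CeCl3·7H2O in MeOH at −40 °C (Luche conditions; the enone carbonyl is reduced first) should give the triol allyl (2Z,4E)-5-[(1R,6S)-1,4-dihydroxy-6-(hydroxymethyl)-2,6-dimethylcyclohex-2-en-1-yl]-3-methylpenta-2,4-dienoate F4 as C4' epimers. Acylation with 16 (dicyclohexylcarbodiimide, the pyridinium salt of step 10, −20 °C) at the primary hydroxyl gives allyl (2Z,4E)-5-[(1R,6S)-1,4-dihydroxy-6-({[(3R)-3-hydroxy-5-methoxy-3-methyl-5-oxopentanoyl]oxy}methyl)-2,6-dimethylcyclohex-2-en-1-yl]-3-methylpenta-2,4-dienoate F5. MnO2 in CH2Cl2 then re-oxidises the allylic C4' alcohol and the route is rejoined at 17.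

**Step 3.** β-Hydride elimination may go the wrong way (allylic alcohols instead of the aldehyde), palladium hydride may isomerise the 2Z alkene, and the aryl palladium species may add to the dienoate. The fallback replaces the Heck reaction by an sp2–sp3 cross-coupling and sets out from 5. Hydroboration of tert-butyldimethyl[(2-methylprop-2-en-1-yl)oxy]silane with 9-borabicyclo[3.3.1]nonane gives 9-[3-(tert-butyldimethylsilyloxy)-2-methylpropyl]-9-borabicyclo[3.3.1]nonane F6. Suzuki–Miyaura coupling of F6 with 5 (PdCl2(dppf), K3PO4, DMF/H2O, 50 °C) should give (2Z,4E)-5-{5-[3-(tert-butyldimethylsilyloxy)-2-methylpropyl]-3-methylfuran-2-yl}-3-methylpenta-2,4-dienoic acid F7. Allylation as in step 4 gives allyl (2Z,4E)-5-{5-[3-(tert-butyldimethylsilyloxy)-2-methylpropyl]-3-methylfuran-2-yl}-3-methylpenta-2,4-dienoate F8. HF·pyridine gives allyl (2Z,4E)-5-[5-(3-hydroxy-2-methylpropyl)-3-methylfuran-2-yl]-3-methylpenta-2,4-dienoate F9. Dess–Martin periodinane oxidation then rejoins the route at 8.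

## Further compounds

F1 | step 7 | allyl (2Z,4E)-5-[(1S,6S)-6-formyl-1-hydroxy-2,6-dimethyl-4-oxocyclohex-2-en-1-yl]-3-methylpenta-2,4-dienoate | O=C[C@@]1(C)CC(=O)C=C(C)[C@@]1(O)/C=C/C(C)=C\C(=O)OCC=C
F2 | step 7 | allyl (2Z,4E)-5-[(1S,6R)-1-hydroxy-6-(hydroxymethyl)-2,6-dimethyl-4-oxocyclohex-2-en-1-yl]-3-methylpenta-2,4-dienoate | OC[C@@]1(C)CC(=O)C=C(C)[C@@]1(O)/C=C/C(C)=C\C(=O)OCC=C
F3 | step 7 | allyl (2Z,4E)-5-[(1S,6R)-1-hydroxy-6-({[(3R)-3-hydroxy-5-methoxy-3-methyl-5-oxopentanoyl]oxy}methyl)-2,6-dimethyl-4-oxocyclohex-2-en-1-yl]-3-methylpenta-2,4-dienoate | COC(=O)C[C@@](C)(O)CC(=O)OC[C@@]1(C)CC(=O)C=C(C)[C@@]1(O)/C=C/C(C)=C\C(=O)OCC=C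
F4 | step 8 | allyl (2Z,4E)-5-[(1R,6S)-1,4-dihydroxy-6-(hydroxymethyl)-2,6-dimethylcyclohex-2-en-1-yl]-3-methylpenta-2,4-dienoate (C4 epimers) | OC[C@]1(C)CC(O)C=C(C)[C@]1(O)/C=C/C(C)=C\C(=O)OCC=C
F5 | step 8 | allyl (2Z,4E)-5-[(1R,6S)-1,4-dihydroxy-6-({[(3R)-3-hydroxy-5-methoxy-3-methyl-5-oxopentanoyl]oxy}methyl)-2,6-dimethylcyclohex-2-en-1-yl]-3-methylpenta-2,4-dienoate (C4 epimers) | COC(=O)C[C@@](C)(O)CC(=O)OC[C@]1(C)CC(O)C=C(C)[C@]1(O)/C=C/C(C)=C\C(=O)OCC=C
F6 | step 3 | 9-[3-(tert-butyldimethylsilyloxy)-2-methylpropyl]-9-borabicyclo[3.3.1]nonane (racemic) | CC(CO[Si](C)(C)C(C)(C)C)CB1C2CCCC1CCC2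
F7 | step 3 | (2Z,4E)-5-{5-[3-(tert-butyldimethylsilyloxy)-2-methylpropyl]-3-methylfuran-2-yl}-3-methylpenta-2,4-dienoic acid (racemic) | CC(CO[Si](C)(C)C(C)(C)C)Cc1cc(C)c(/C=C/C(C)=C\C(=O)O)o1
F8 | step 3 | allyl (2Z,4E)-5-{5-[3-(tert-butyldimethylsilyloxy)-2-methylpropyl]-3-methylfuran-2-yl}-3-methylpenta-2,4-dienoate (racemic) | CC(CO[Si](C)(C)C(C)(C)C)Cc1cc(C)c(/C=C/C(C)=C\C(=O)OCC=C)o1
F9 | step 3 | allyl (2Z,4E)-5-[5-(3-hydroxy-2-methylpropyl)-3-methylfuran-2-yl]-3-methylpenta-2,4-dienoate (racemic) | CC(CO)Cc1cc(C)c(/C=C/C(C)=C\C(=O)OCC=C)o1
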